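## Retrosynthetic overview

1. Target 13 ⇐ aryl boronate 12 (phenol revealed last by C–B oxidation) ⇐ oxolane ester 10 (ester → CH2OAc, carbinol → OAc).
2. Oxolane ring of 10 ⇐ triol 8 by O1–C5 Williamson closure; 8 ⇐ keto lactone 6 by chelation-controlled ketone reduction and lactone reduction.
3. 6 ⇐ lactone 4 + 4-methoxybenzoyl chloride 5 (Claisen C-acylation at C4, thermodynamic trans).
4. Key disconnection: C2–C3 bond of lactone 4 ⇐ aldehyde 1 + enal 2 by a carbene-catalysed homoenolate [3+2] annulation, in which the β-carbon of the enal is the nucleophile.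
5. Ring order: γ-lactone (step 1), opened (step 3), then the oxolane (step 4).

Assumptions and abbreviation:
- ArB = 4-(4,4,5,5-tetramethyl-1,3,2-dioxaborolan-2-yl)phenyl, a masked 4-hydroxyphenyl group.
- The (5aR,10bS) triazolium salt is assumed to give the (2R) lactone; if the sense is the opposite, its (5aS,10bR) antipode is used.
- tert-Butyl (E)-4-oxobut-2-enoate (2) is taken as a purchased building block.

## Route

Step 1
Reactants: 1 4-(4,4,5,5-tetramethyl-1,3,2-dioxaborolan-2-yl)benzaldehyde; 2 tert-butyl (E)-4-oxobut-2-enoate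
Product: 4 tert-butyl (2R,3R)-5-oxo-2-(ArB)oxolane-3-carboxylate (2,3-trans), via cis-lactone 3 (not isolated)
Conditions: 1 (2 equiv), 2 added over 4 h, (5aR,10bS)-2-(2,4,6-trimethylphenyl)-5a,10b-dihydro-4H,6H-indeno[2,1-b][1,2,4]triazolo[4,3-d][1,4]oxazin-2-ium chloride (10 mol%), DBU (20 mol%), THF, 0 °C to rt; then DBU (0.5 equiv), rt, 6 h
Reagents that add atoms: none
Why: Proposed new method: the carbene adds to the aldehyde of 2 and the ester-conjugated Breslow intermediate reacts as a homoenolate, so the normally electrophilic β-carbon of the enal attacks the aldehyde carbon of 1 on the face left open by the indane backbone (setting C2 as R), tautomerisation to the acyl azolium and lactonisation release the carbene, and DBU equilibrates the acidic C3 (α to the ester) to the more stable 2,3-trans isomer; the closest known chemistry is the NHC-catalysed homoenolate [3+2] annulation of cinnamaldehydes with aryl aldehydes to γ-butyrolactones.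

Step 2
Reactants: 4 tert-butyl (2R,3R)-5-oxo-2-(ArB)oxolane-3-carboxylate; 5 4-methoxybenzoyl chloride
Product: 6 tert-butyl (2R,3R,4S)-4-(4-methoxybenzoyl)-5-oxo-2-(ArB)oxolane-3-carboxylate
Conditions: LiN(SiMe3)2 (2.1 equiv), THF, −78 °C, 30 min; then 5 (1.05 equiv), −78 to −40 °C; aq. NH4Cl
Reagents that add atoms: none
Why: Crossed Claisen condensation (C-acylation of a lithium lactone enolate): the lactone α-CH2 is deprotonated kinetically, the second equivalent of base holds 6 as its stabilised enolate, and protonation on work-up places the aroyl group trans to the C3 ester (thermodynamic control at the acidic C4).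

Step 3
Reactants: 6 tert-butyl (2R,3R,4S)-4-(4-methoxybenzoyl)-5-oxo-2-(ArB)oxolane-3-carboxylate
Product: 8 tert-butyl (2R,3R,4S)-4-hydroxy-2-[(R)-hydroxy(ArB)methyl]-3-(hydroxymethyl)-4-(4-methoxyphenyl)butanoate, via hydroxy lactone 7 (not isolated)
Conditions: Zn(BH4)2 (1.5 equiv, ethereal stock solution), Et2O/THF, −30 °C, 2 h; then LiBH4 (3 equiv), 0 °C, 3 h; aq. NH4Cl
Reagents that add atoms: none
Why: Chelation-controlled reduction of a β-keto lactone: zinc bridges the ketone and lactone carbonyls and hydride enters the ketone face opposite the C3 substituent, giving the syn (S) carbinol, after which LiBH4 reduces the lactone to the 1,4-diol while the tert-butyl ester is left untouched.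

Step 4
Reactants: 8 tert-butyl (2R,3R,4S)-4-hydroxy-2-[(R)-hydroxy(ArB)methyl]-3-(hydroxymethyl)-4-(4-methoxyphenyl)butanoate
Product: 10 tert-butyl (2R,3R,4R)-4-[(S)-hydroxy(4-methoxyphenyl)methyl]-2-(ArB)oxolane-3-carboxylate, via primary tosylate 9 (not isolated)
Conditions: TsCl (1.1 equiv), pyridine, 0 °C, 6 h; then 45 °C, 4 h
Reagents that add atoms: 4-methylbenzenesulfonyl chloride, Cc1ccc(cc1)S(=O)(=O)Cl (its atoms are held by 9 only and leave on ring closure)
Why: Selective sulfonylation of the only primary hydroxyl followed by intramolecular Williamson etherification (5-exo-tet) by the benzylic hydroxyl four atoms away; no stereocentre is touched, so the oxolane inherits the 2,3-trans-3,4-trans arrangement, and the competing 4-exo closure to an oxetane is much slower.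

Step 5
Reactants: 10 tert-butyl (2R,3R,4R)-4-[(S)-hydroxy(4-methoxyphenyl)methyl]-2-(ArB)oxolane-3-carboxylate
Product: 12 [(2R,3S,4R)-4-[(S)-acetyloxy(4-methoxyphenyl)methyl]-2-(ArB)oxolan-3-yl]methyl acetate, via diol 11 (not isolated)
Conditions: iBu2AlH (5 equiv), CH2Cl2, −78 to 0 °C; then pyridine, DMAP (0.2 equiv), Ac2O (8 equiv), 0 °C to rt; aq. potassium sodium tartrate
Reagents that add atoms: acetic anhydride, CC(=O)OC(C)=O
Why: Hydride reduction of the tert-butyl ester to the primary alkoxide followed by acetylation of both aluminium alkoxides in the same flask (reductive acetylation), which leaves the aryl boronate and all four stereocentres untouched.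

Step 6
Reactants: 12 [(2R,3S,4R)-4-[(S)-acetyloxy(4-methoxyphenyl)methyl]-2-(ArB)oxolan-3-yl]methyl acetate
Product: 13 [(2R,3S,4R)-4-[(S)-acetyloxy(4-methoxyphenyl)methyl]-2-(4-hydroxyphenyl)oxolan-3-yl]methyl acetate (CNP0231272.1)
Conditions: 2KHSO5·KHSO4·K2SO4 (1 equiv), NaHCO3, acetone/H2O, 0 °C, 10 min; aq. NaHSO3
Reagents that add atoms: potassium peroxymonosulfate, [K+].[O-]S(=O)(=O)OO
Why: Oxidation of an aryl boronic ester (boron-to-oxygen 1,2-aryl shift in the peroxide adduct, then hydrolysis) is fast at 0 °C under buffered conditions that touch neither the two acetates nor the benzylic C–O bonds.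

## Compound list

1 | 4-(4,4,5,5-tetramethyl-1,3,2-dioxaborolan-2-yl)benzaldehyde | O=Cc1ccc(B2OC(C)(C)C(C)(C)O2)cc1 | starting material
2 | tert-butyl (E)-4-oxobut-2-enoate | O=C/C=C/C(=O)OC(C)(C)C | starting material
3 | tert-butyl (2R,3S)-5-oxo-2-[4-(4,4,5,5-tetramethyl-1,3,2-dioxaborolan-2-yl)phenyl]oxolane-3-carboxylate (cis, not isolated) | O=C1C[C@H](C(=O)OC(C)(C)C)[C@H](c2ccc(B3OC(C)(C)C(C)(C)O3)cc2)O1 | intermediate
4 | tert-butyl (2R,3R)-5-oxo-2-[4-(4,4,5,5-tetramethyl-1,3,2-dioxaborolan-2-yl)phenyl]oxolane-3-carboxylate (trans) | O=C1C[C@@H](C(=O)OC(C)(C)C)[C@H](c2ccc(B3OC(C)(C)C(C)(C)O3)cc2)O1 | intermediate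
5 | 4-methoxybenzoyl chloride | COc1ccc(C(Cl)=O)cc1 | starting material
6 | tert-butyl (2R,3R,4S)-4-(4-methoxybenzoyl)-5-oxo-2-[4-(4,4,5,5-tetramethyl-1,3,2-dioxaborolan-2-yl)phenyl]oxolane-3-carboxylate | COc1ccc(C(=O)[C@H]2C(=O)O[C@@H](c3ccc(B4OC(C)(C)C(C)(C)O4)cc3)[C@@H]2C(=O)OC(C)(C)C)cc1 | intermediate
7 | tert-butyl (2R,3R,4S)-4-[(S)-hydroxy(4-methoxyphenyl)methyl]-5-oxo-2-[4-(4,4,5,5-tetramethyl-1,3,2-dioxaborolan-2-yl)phenyl]oxolane-3-carboxylate (not isolated) | COc1ccc([C@@H](O)[C@H]2C(=O)O[C@@H](c3ccc(B4OC(C)(C)C(C)(C)O4)cc3)[C@@H]2C(=O)OC(C)(C)C)cc1 | intermediate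
8 | tert-butyl (2R,3R,4S)-4-hydroxy-2-[(R)-hydroxy[4-(4,4,5,5-tetramethyl-1,3,2-dioxaborolan-2-yl)phenyl]methyl]-3-(hydroxymethyl)-4-(4-methoxyphenyl)butanoate | COc1ccc([C@@H](O)[C@H]([C@@H](C(=O)OC(C)(C)C)[C@@H](O)c2ccc(B3OC(C)(C)C(C)(C)O3)cc2)CO)cc1 | intermediate
9 | tert-butyl (2R,3R,4S)-4-hydroxy-2-[(R)-hydroxy[4-(4,4,5,5-tetramethyl-1,3,2-dioxaborolan-2-yl)phenyl]methyl]-4-(4-methoxyphenyl)-3-[(4-methylbenzenesulfonyl)oxymethyl]butanoate (not isolated) | COc1ccc([C@@H](O)[C@H]([C@@H](C(=O)OC(C)(C)C)[C@@H](O)c2ccc(B3OC(C)(C)C(C)(C)O3)cc2)COS(=O)(=O)c2ccc(C)cc2)cc1 | intermediate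
10 | tert-butyl (2R,3R,4R)-4-[(S)-hydroxy(4-methoxyphenyl)methyl]-2-[4-(4,4,5,5-tetramethyl-1,3,2-dioxaborolan-2-yl)phenyl]oxolane-3-carboxylate | COc1ccc([C@@H](O)[C@H]2CO[C@@H](c3ccc(B4OC(C)(C)C(C)(C)O4)cc3)[C@@H]2C(=O)OC(C)(C)C)cc1 | intermediate
11 | [(2R,3S,4R)-4-[(S)-hydroxy(4-methoxyphenyl)methyl]-2-[4-(4,4,5,5-tetramethyl-1,3,2-dioxaborolan-2-yl)phenyl]oxolan-3-yl]methanol (not isolated, present as its aluminium alkoxide) | COc1ccc([C@@H](O)[C@H]2CO[C@@H](c3ccc(B4OC(C)(C)C(C)(C)O4)cc3)[C@@H]2CO)cc1 | intermediate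
12 | [(2R,3S,4R)-4-[(S)-acetyloxy(4-methoxyphenyl)methyl]-2-[4-(4,4,5,5-tetramethyl-1,3,2-dioxaborolan-2-yl)phenyl]oxolan-3-yl]methyl acetate | COc1ccc([C@@H](OC(C)=O)[C@H]2CO[C@@H](c3ccc(B4OC(C)(C)C(C)(C)O4)cc3)[C@@H]2COC(C)=O)cc1 | intermediate
13 | [(2R,3S,4R)-4-[(S)-acetyloxy(4-methoxyphenyl)methyl]-2-(4-hydroxyphenyl)oxolan-3-yl]methyl acetate | COc1ccc([C@@H](OC(C)=O)[C@H]2CO[C@@H](c3ccc(O)cc3)[C@@H]2COC(C)=O)cc1 | target

## Step count and risk

Total step count: 6. Longest linear sequence: 6 steps (1 and 2 to 13).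

The three steps most likely to fail are steps 1, 4 and 5.

Step 1 (new annulation; the ester-stabilised homoenolate may be protonated instead of adding, and the enantioselectivity is untested). The fallback sets out from 1 and comes back at 4. A thiazolium-catalysed Stetter reaction (3-benzyl-5-(2-hydroxyethyl)-4-methylthiazolium chloride, Et3N, dioxane, 70 °C) adds the acyl anion of 1 to commercial di-tert-butyl fumarate and gives racemic di-tert-butyl 2-[4-(4,4,5,5-tetramethyl-1,3,2-dioxaborolan-2-yl)benzoyl]butanedioate F1. Its C2 is configurationally labile, so asymmetric transfer hydrogenation under dynamic kinetic resolution (RuCl[(R,R)-TsNCH(Ph)CH(Ph)NH2](p-cymene), HCO2H/Et3N) gives di-tert-butyl 2-[(R)-hydroxy[4-(4,4,5,5-tetramethyl-1,3,2-dioxaborolan-2-yl)phenyl]methyl]butanedioate F2. Warming F2 with DBU in toluene closes the γ-lactone with loss of tert-butanol and equilibrates C3 to trans, which returns to 4.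

Step 4 (the tosylation must pick one hydroxyl of three, and the second benzylic hydroxyl or the ester carbonyl could compete in the closure). The fallback sets out from 6 and comes back at 10. Only the ketone is reduced (Zn(BH4)2, −30 °C) and 7 is isolated. Silylation of the carbinol (tBuMe2SiOSO2CF3, 2,6-lutidine) gives tert-butyl (2R,3R,4S)-4-[(S)-[tert-butyl(dimethyl)silyl]oxy(4-methoxyphenyl)methyl]-5-oxo-2-(ArB)oxolane-3-carboxylate F3. LiBH4 opens the lactone to tert-butyl (2R,3R,4S)-4-[tert-butyl(dimethyl)silyl]oxy-2-[(R)-hydroxy(ArB)methyl]-3-(hydroxymethyl)-4-(4-methoxyphenyl)butanoate F4, which has only one free secondary hydroxyl. A Mitsunobu cyclodehydration (PPh3, diisopropyl azodicarboxylate, THF) closes it to tert-butyl (2R,3R,4R)-4-[(S)-[tert-butyl(dimethyl)silyl]oxy(4-methoxyphenyl)methyl]-2-(ArB)oxolane-3-carboxylate F5, and HF·pyridine removes the silyl group to return to 10.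

Step 5 (the boronate may not survive iBu2AlH at 0 °C, and the one-flask acetylation of the hindered aluminium alkoxides may be incomplete). The fallback sets out from 10 and comes back at 13. The boron is oxidised first (2KHSO5·KHSO4·K2SO4, NaHCO3, acetone/H2O) to tert-butyl (2R,3R,4R)-2-(4-hydroxyphenyl)-4-[(S)-hydroxy(4-methoxyphenyl)methyl]oxolane-3-carboxylate F6. LiAlH4 then reduces the ester to 4-[(2R,3S,4R)-3-(hydroxymethyl)-4-[(S)-hydroxy(4-methoxyphenyl)methyl]oxolan-2-yl]phenol F7. Ac2O/pyridine gives [(2R,3S,4R)-2-(4-acetyloxyphenyl)-4-[(S)-acetyloxy(4-methoxyphenyl)methyl]oxolan-3-yl]methyl acetate F8, and pyrrolidine (1.1 equiv, CH2Cl2, 0 °C) cleaves only the aryl acetate to give 13.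

## Further compounds

F1 | step 1 | di-tert-butyl 2-[4-(4,4,5,5-tetramethyl-1,3,2-dioxaborolan-2-yl)benzoyl]butanedioate (racemic) | CC(C)(C)OC(=O)CC(C(=O)OC(C)(C)C)C(=O)c1ccc(B2OC(C)(C)C(C)(C)O2)cc1
F2 | step 1 | di-tert-butyl 2-[(R)-hydroxy[4-(4,4,5,5-tetramethyl-1,3,2-dioxaborolan-2-yl)phenyl]methyl]butanedioate (both C2 epimers) | CC(C)(C)OC(=O)CC(C(=O)OC(C)(C)C)[C@@H](O)c1ccc(B2OC(C)(C)C(C)(C)O2)cc1
F3 | step 4 | tert-butyl (2R,3R,4S)-4-[(S)-[tert-butyl(dimethyl)silyl]oxy(4-methoxyphenyl)methyl]-5-oxo-2-[4-(4,4,5,5-tetramethyl-1,3,2-dioxaborolan-2-yl)phenyl]oxolane-3-carboxylate | COc1ccc([C@@H](O[Si](C)(C)C(C)(C)C)[C@H]2C(=O)O[C@@H](c3ccc(B4OC(C)(C)C(C)(C)O4)cc3)[C@@H]2C(=O)OC(C)(C)C)cc1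
F4 | step 4 | tert-butyl (2R,3R,4S)-4-[tert-butyl(dimethyl)silyl]oxy-2-[(R)-hydroxy[4-(4,4,5,5-tetramethyl-1,3,2-dioxaborolan-2-yl)phenyl]methyl]-3-(hydroxymethyl)-4-(4-methoxyphenyl)butanoate | COc1ccc([C@@H](O[Si](C)(C)C(C)(C)C)[C@H]([C@@H](C(=O)OC(C)(C)C)[C@@H](O)c2ccc(B3OC(C)(C)C(C)(C)O3)cc2)CO)cc1
F5 | step 4 | tert-butyl (2R,3R,4R)-4-[(S)-[tert-butyl(dimethyl)silyl]oxy(4-methoxyphenyl)methyl]-2-[4-(4,4,5,5-tetramethyl-1,3,2-dioxaborolan-2-yl)phenyl]oxolane-3-carboxylate | COc1ccc([C@@H](O[Si](C)(C)C(C)(C)C)[C@H]2CO[C@@H](c3ccc(B4OC(C)(C)C(C)(C)O4)cc3)[C@@H]2C(=O)OC(C)(C)C)cc1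
F6 | step 5 | tert-butyl (2R,3R,4R)-2-(4-hydroxyphenyl)-4-[(S)-hydroxy(4-methoxyphenyl)methyl]oxolane-3-carboxylate | COc1ccc([C@@H](O)[C@H]2CO[C@@H](c3ccc(O)cc3)[C@@H]2C(=O)OC(C)(C)C)cc1
F7 | step 5 | 4-[(2R,3S,4R)-3-(hydroxymethyl)-4-[(S)-hydroxy(4-methoxyphenyl)methyl]oxolan-2-yl]phenol | COc1ccc([C@@H](O)[C@H]2CO[C@@H](c3ccc(O)cc3)[C@@H]2CO)cc1
F8 | step 5 | [(2R,3S,4R)-2-(4-acetyloxyphenyl)-4-[(S)-acetyloxy(4-methoxyphenyl)methyl]oxolan-3-yl]methyl acetate | COc1ccc([C@@H](OC(C)=O)[C@H]2CO[C@@H](c3ccc(OC(C)=O)cc3)[C@@H]2COC(C)=O)cc1
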